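## Retrosynthetic overview

1. Target 11 comes from vinylogous ester 8 by brominative aromatisation. Ring B is carried as a cyclohexane-1,3-dione: its single enol OH becomes the OMe and its remaining C=O becomes the free OH. Both ring-B bromines enter in the same operation.
2. The key disconnection is the diaryl ether C–O bond, since the molecule has no C–C bond outside its two rings. C2 of the 1,3-dione is normally a nucleophile, like the phenol oxygen it must bond to. Its polarity is reversed as the phenyliodonium ylide 6, an enolonium equivalent, which phenol 4 captures.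
3. Phenol 4 comes from 2,4,6-tribromoanisole 1 by ortho-selective Br/Li exchange, borylation and oxidation. This fixes the ring-A pattern (Br ortho and para to OMe).
4. No ring is built. Ring A is bought aromatic; the ring-B carbocycle is bought as 5 and becomes aromatic in the last step.

Assumption: 11 has no stereocentre and no hindered axis (diaryl ethers of this substitution rotate freely), so it is achiral and there is no enantiomer to select.

## Route

Step 1
Reactants: 1 2,4,6-tribromoanisole
Product: 4 3,5-dibromo-2-methoxyphenol, via aryllithium 2 (not isolated), via dimethyl arylboronate 3 (not isolated)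
Conditions: n-BuLi (1.0 equiv), Et2O, −78 °C; B(OMe)3 (1.5 equiv), −78 °C to rt; AcOH, 30% aq. H2O2, 0 °C to rt
Reagents that add atoms: hydrogen peroxide, OO (phenol oxygen of 4); n-butyllithium, [Li]CCCC (Li of 2 only); trimethyl borate, COB(OC)OC (B(OMe)2 of 3 only)
Why: Bromine–lithium exchange takes one of the two equivalent bromines ortho to OMe (lithium is held by the methoxy oxygen and the crowded C–Br is relieved, effects the para C–Br lacks), and borylation followed by peroxide oxidation (1,2-aryl shift from boron to oxygen) gives the phenol without touching the other two C–Br bonds; no stereocentre is formed.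

Step 2
Reactants: 5 cyclohexane-1,3-dione
Product: 6 2-(phenyl-λ3-iodanylidene)cyclohexane-1,3-dione
Conditions: PhI(OAc)2 (1.0 equiv), KOH (2 equiv), MeOH, 0 °C, 2 h; precipitate with water, store cold
Reagents that add atoms: (diacetoxyiodo)benzene, CC(=O)OI(OC(C)=O)c1ccccc1
Why: The enolate of the acidic 1,3-dione displaces both acetates at iodine(III) (iodonium ylide formation by ligand exchange), placing the excellent leaving group PhI on C2 and turning this normally nucleophilic carbon into an acceptor; no stereocentre is formed.

Step 3
Reactants: 4 3,5-dibromo-2-methoxyphenol; 6 2-(phenyl-λ3-iodanylidene)cyclohexane-1,3-dione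
Product: 8 2-(3,5-dibromo-2-methoxyphenoxy)-3-methoxycyclohex-2-en-1-one, via aryloxy dione enol 7 (not isolated)
Conditions: Rh2(OAc)4 (1 mol %), 4 (1.5 equiv, excess recovered by NaOH wash), CH2Cl2, 6 added in portions, 25 to 40 °C; evaporate; HC(OMe)3 (3 equiv), TsOH·H2O (5 mol %), MeOH, 50 °C
Reagents that add atoms: trimethyl orthoformate, COC(OC)OC (delivers the OCH3 together with the solvent methanol, CO)
Why: Rh(II)-catalysed expulsion of PhI from 6 lets the phenol oxygen of 4 bond to the now electrophilic C2 (carbenoid O–H insertion with an iodonium ylide as diazo surrogate), the twice-brominated ring of 4 being too electron-poor for competing C–H attack, and the symmetric enol 7 then gives its only possible methyl vinylogous ester by acid-catalysed enol etherification, which decides which ring-B oxygen ends as OMe and which as OH; no stereocentre is formed.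

Step 4
Reactants: 8 2-(3,5-dibromo-2-methoxyphenoxy)-3-methoxycyclohex-2-en-1-one
Product: 11 4,6-dibromo-2-(3,5-dibromo-2-methoxyphenoxy)-3-methoxyphenol (target), via bromo enone 9 (not isolated), via methoxyphenol 10 (not isolated)
Conditions: NBS (3.05 equiv), NaOAc (1.5 equiv), MeCN–AcOH 10:1, 0 to 60 °C; aq. Na2S2O3 quench
Reagents that add atoms: N-bromosuccinimide, O=C1CCC(=O)N1Br
Why: Halogenation–dehydrohalogenation aromatisation followed by electrophilic aromatic bromination: the first NBS brominates the saturated flank of the enone, buffered loss of HBr and tautomerisation give phenol 10 (a first bromine at C4 instead of C6 converges on the same product), the two positions ortho and para to OH (para and ortho to OMe) take the other two bromines, deactivated ring A stays untouched, the acetate buffer protects the methyl enol ether from HBr, and the stereocentre of racemic 9 disappears on aromatisation.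

## Compound list

1 | 2,4,6-tribromoanisole (1,3,5-tribromo-2-methoxybenzene) | COc1c(Br)cc(Br)cc1Br | starting material
2 | (3,5-dibromo-2-methoxyphenyl)lithium | [Li]c1cc(Br)cc(Br)c1OC | intermediate (not isolated)
3 | dimethyl (3,5-dibromo-2-methoxyphenyl)boronate | COB(OC)c1cc(Br)cc(Br)c1OC | intermediate (not isolated)
4 | 3,5-dibromo-2-methoxyphenol | COc1c(O)cc(Br)cc1Br | intermediate
5 | cyclohexane-1,3-dione | O=C1CCCC(=O)C1 | starting material
6 | 2-(phenyl-λ3-iodanylidene)cyclohexane-1,3-dione (drawn as the iodonium enolate) | O=C1CCCC([O-])=C1[I+]c1ccccc1 | intermediate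
7 | 2-(3,5-dibromo-2-methoxyphenoxy)-3-hydroxycyclohex-2-en-1-one (enol of the 2-aryloxy-1,3-dione) | COc1c(Br)cc(Br)cc1OC1=C(O)CCCC1=O | intermediate (not isolated)
8 | 2-(3,5-dibromo-2-methoxyphenoxy)-3-methoxycyclohex-2-en-1-one | COC1=C(Oc2cc(Br)cc(Br)c2OC)C(=O)CCC1 | intermediate
9 | 6-bromo-2-(3,5-dibromo-2-methoxyphenoxy)-3-methoxycyclohex-2-en-1-one (racemic; drawn as the C6 bromide) | COC1=C(Oc2cc(Br)cc(Br)c2OC)C(=O)C(Br)CC1 | intermediate (not isolated)
10 | 2-(3,5-dibromo-2-methoxyphenoxy)-3-methoxyphenol | COc1cccc(O)c1Oc1cc(Br)cc(Br)c1OC | intermediate (not isolated)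
11 | 4,6-dibromo-2-(3,5-dibromo-2-methoxyphenoxy)-3-methoxyphenol (achiral) | COc1c(Br)cc(Br)cc1Oc1c(O)c(Br)cc(Br)c1OC | target

## Step count

Total step count: 4.
Longest linear sequence: 3 (steps 1, 3, 4).

## Steps most likely to fail

**Step 3 carries the most risk.**
- The ylide can rearrange by phenyl migration to oxygen.
- The acidic product 7 can compete with 4 for the electrophilic carbon.
- The ortho-methoxy, electron-poor phenol is a modest nucleophile.

The fallback sets out from 4 and comes back at 7. It makes the C–O bond on an open chain by ordinary substitution and closes ring B afterwards. Methyl 5-oxohexanoate is brominated at its methyl group (Br2, MeOH, 0 °C) to methyl 6-bromo-5-oxohexanoate F1. Phenol 4 is alkylated with it (K2CO3, acetone) to methyl 6-(3,5-dibromo-2-methoxyphenoxy)-5-oxohexanoate F2. KOt-Bu in THF then closes the six-membered ring by intramolecular Claisen (Dieckmann-type) condensation of the ArOCH2 carbon onto the ester. This gives 7, which is etherified to 8 as in step 3.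

**Step 4 is next.**
- The methyl enol ether may be lost before aromatisation, giving the resorcinol.
- HBr loss from 9 may be sluggish under the mild buffer.

The fallback sets out from 8 and comes back at 10. It separates dehydrogenation from bromination. Soft enolisation (TMSOTf, Et3N, CH2Cl2, 0 °C) gives 2-(3,5-dibromo-2-methoxyphenoxy)-1-methoxy-3-(trimethylsilyloxy)cyclohexa-1,3-diene F3. DDQ in toluene at rt dehydrogenates F3 to 10 after aqueous work-up. Isolated 10 then needs only NBS (2.0 equiv, MeCN, 0 °C) to reach 11.

**Step 1 is third.**
- Some para exchange or double exchange would give phenol isomers that are hard to separate.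
- The hindered boronate may protodeboronate.

The fallback sets out from 2 and comes back at 4. The oxygen is installed by an aryl shift from carbon instead of boron. Aryllithium 2 is quenched with DMF to 3,5-dibromo-2-methoxybenzaldehyde F4. This aldehyde is crystalline, so isomers can be removed by recrystallisation. It is also available from 3,5-dibromosalicylaldehyde and MeI if the exchange itself is the weak point. Baeyer–Villiger oxidation (mCPBA, CH2Cl2, 40 °C) gives 3,5-dibromo-2-methoxyphenyl formate F5. Methanolysis (cat. Et3N, MeOH) then releases 4.

## Further compounds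

F1 | step 3 | methyl 6-bromo-5-oxohexanoate | COC(=O)CCCC(=O)CBr
F2 | step 3 | methyl 6-(3,5-dibromo-2-methoxyphenoxy)-5-oxohexanoate | COC(=O)CCCC(=O)COc1cc(Br)cc(Br)c1OC
F3 | step 4 | 2-(3,5-dibromo-2-methoxyphenoxy)-1-methoxy-3-(trimethylsilyloxy)cyclohexa-1,3-diene | COC1=C(Oc2cc(Br)cc(Br)c2OC)C(O[Si](C)(C)C)=CCC1
F4 | step 1 | 3,5-dibromo-2-methoxybenzaldehyde | COc1c(Br)cc(Br)cc1C=O
F5 | step 1 | 3,5-dibromo-2-methoxyphenyl formate | COc1c(Br)cc(Br)cc1OC=O
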